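(The readings are calculated from invented constants; noise was put on by code.)

The red run has gone slow by its end: from 91 min to 130 min its G gains 1.50% of the J charged, and G then stands at 55.4% of that charge.

| flask | J | Z | time |
|---|---|---|---|
| red | 0.100 M | 0.00300 M |  |
| grey | 0.0400 M | 0.00300 M |  |
| teal | 0.100 M | 0.00150 M |  |
| ochre | 0.0500 M | 0.00150 M | 130 min |

| run | time / min | [G] / M |
|---|---|---|
| red run | 9.9 | 0.0212 |
| red run | 30 | 0.0390 |
| red run | 57 | 0.0476 |
| red run | 91 | 0.0539 |
| red run | 130 | 0.0554 |
| grey run | 9.9 | 0.0096 |
| grey run | 30 | 0.0205 |
| grey run | 57 | 0.0263 |
| grey run | 91 | 0.0290 |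
| grey run | 130 | 0.0297 |
| teal run | 9.9 | 0.0122 |
| teal run | 30 | 0.0233 |
| teal run | 57 | 0.0325 |
| teal run | 91 | 0.0353 |
| teal run | 130 | 0.0387 |

(readings scatter by 5 × 10⁻⁴ M)

1. how the opening rate goes with [Z] round the charge of the red run: the exponent of the rate at two percent of J gone to G
2. how the opening rate goes with [J] round the charge of the red run: the exponent of the rate at two percent of J gone to G (one fixed amount of G, the same in the runs compared)
3. G in the ochre run at 130 min, as a share of the J charged

- Overall: J -> G, with Z as catalyst.
- Constant volume, constant temperature.
- Bound and free are read together.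
- An order is taken over about fifteen percent of the charge, up and down.

The quick number for ochre can come from one quantity, the load: J charged per Z charged, 33.3 in the red run, which is the turnover number that full conversion of red's J to G asks of Z. The last readings go with it. Grey, at load 13.3, stands at 74.2%; red stands at 55.4%; teal, at load 66.7, stands at 38.7%.

Ochre carries load 33.3, the same as red, so my reckoning takes ochre for the red run on a slower clock. With Z at half of red's, its 130 min count as 65.0 min of red. A straight line between red's readings at 57 min and 91 min gives 49.1%, a little low on a curve that bends this way.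

The forecast reads the stops thus: “The catalyst dies, or product shuts it down.” It gives 51% for ochre, between 46% and 57%, which is higher than my line, with orders 0.85 in Z and 0.7 in J.

The simulation gives 52.7% for ochre, inside the forecast's range, and orders 1.0 in Z and 1.0 in J, the second above the forecast's range.

    Z + J → G + Z (11.34 M⁻¹ min⁻¹)
    Z + G ⇌ ZG, settled at all times (10.30 M⁻¹)
    2 J → Gy (0.2580 M⁻¹ min⁻¹)

G in the red run came to half of red's J charged at 65.8 min, later than the 65.0 min of red that load and clock made of ochre's 130 min, yet G in ochre stands above my line by 3.6 percentage points. G in the grey run, at load 13.3 against red's 33.3, came to half of grey's J charged sooner, at 29.4 min.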